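**Plan**

- Retrosynthetic cuts, in order: the cinnamate C–O bond; the isopropyl–carbinol C–C bond; the CH2–CH2 bond of the cyclopentane (as the C=C of a cyclopentenone); then the two C–C bonds from the ring-fusion carbons to the oxygenated CH and to the CH2 next to the ketone of the cycloheptenone ([5+2] cycloaddition of a 3-oxidopyrylium).
- Forward order: the cycloheptenone is made first, inside an 8-oxabicyclo[3.2.1]octenone whose oxygen bridge is a temporary ring. The bridge is cut with SmI2, the cyclopentane is closed last by aldol condensation, then isopropyl and the ester are added.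
- Enabling feature: the two adjacent CH2 groups are the only unsubstituted atoms of the five-membered ring. One hangs on the quaternary, methyl-bearing ring-fusion carbon and the other on the tertiary carbinol carbon, so they map onto a non-enolisable aldehyde and the CH3 of a methyl ketone in a 1,4-relationship. The γ-oxygenated α-methyl enone of the seven-membered ring is the retron of the oxidopyrylium cycloaddition.
- Stereochemistry: (R)-1-phenylethanol is bought and used as an ester auxiliary (diastereomeric cycloadducts are separated). The cycloaddition sets the three contiguous centres of the seven-membered ring at once (E-alkene gives the trans ring fusion; exo ester ends cis to the carbinol oxygen). The tertiary carbinol follows by addition anti to the angular methyl.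

Key step: step 10

Remark: only the cycloadduct diastereomer drawn as 10 is carried forward, its diastereomer from attack on the other face being removed by chromatography; compounds 1, 6 and 19 are taken as purchasable.

**Route**

Step 1
Reactants: 1 2-(diethoxyphosphoryl)propanoic acid; 2 (R)-1-phenylethanol
Product: 3 (R)-1-phenylethyl 2-(diethoxyphosphoryl)propanoate
Conditions: DCC, DMAP (cat.), CH2Cl2, 0 °C → rt
Reagents that add atoms: none
Why: Steglich esterification attaches the resolving auxiliary; the phosphonate α-centre becomes sp2 in step 2, so its epimer mixture does not matter.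

Step 2
Reactants: 3 (R)-1-phenylethyl 2-(diethoxyphosphoryl)propanoate; 4 methylglyoxal (40% in water)
Product: 5 (R)-1-phenylethyl (E)-2-methyl-4-oxopent-2-enoate
Conditions: K2CO3, THF–H2O, 0 °C → rt
Reagents that add atoms: none
Why: Horner–Wadsworth–Emmons olefination at the aldehyde (not the ketone) carbonyl; α-methyl phosphonoacetates should give the E-trisubstituted enoate with acetyl trans to the ester.

Step 3
Reactants: 6 (3-methylfuran-2-yl)methanol
Product: 7 6-hydroxy-4-methyl-2H-pyran-3(6H)-one
Conditions: mCPBA, CH2Cl2, 0 °C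
Reagents that add atoms: meta-chloroperoxybenzoic acid O=C(OO)c1cccc(Cl)c1
Why: Achmatowicz oxidative ring expansion of a furfuryl alcohol; the furan 3-methyl ends on the enone α-carbon.

Step 4
Reactants: 7 6-hydroxy-4-methyl-2H-pyran-3(6H)-one
Product: 8 4-methyl-5-oxo-5,6-dihydro-2H-pyran-2-yl acetate
Conditions: Ac2O, pyridine, DMAP (cat.), CH2Cl2, 0 °C
Reagents that add atoms: acetic anhydride CC(=O)OC(C)=O
Why: O-acetylation of the hemiacetal installs the leaving group needed to generate the ylide.

Step 5
Reactants: 8 4-methyl-5-oxo-5,6-dihydro-2H-pyran-2-yl acetate; 5 (R)-1-phenylethyl (E)-2-methyl-4-oxopent-2-enoate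
Product: 10 (R)-1-phenylethyl 6-endo-acetyl-3,7-dimethyl-2-oxo-8-oxabicyclo[3.2.1]oct-3-ene-7-exo-carboxylate, via 4-methylpyrylium-3-olate 9 (not isolated)
Conditions: 5 (3 equiv), Et3N (slow addition), MeCN, 50 °C; chromatographic separation of the diastereomers
Reagents that add atoms: none
Why: Base-induced loss of acetate gives the 3-oxidopyrylium ylide, which undergoes [5+2] dipolar cycloaddition: its nucleophilic terminus next to the oxido carbon should bond to the alkene carbon β to the ketone, the ketone should sit endo and the bulkier ester exo, and the E geometry is transferred, so the three ring stereocentres arise together, while the remote auxiliary is expected to give little facial bias and serves to make the two series separable.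

Step 6
Reactants: 10 (R)-1-phenylethyl 6-endo-acetyl-3,7-dimethyl-2-oxo-8-oxabicyclo[3.2.1]oct-3-ene-7-exo-carboxylate
Product: 11 (R)-1-phenylethyl 7-acetyl-6-hydroxy-1,4-dimethyl-3-oxocyclohept-4-ene-1-carboxylate
Conditions: SmI2 (2.5 equiv), THF–MeOH, −78 °C; AcOH quench at −78 °C
Reagents that add atoms: none
Why: Samarium diiodide reduction of the α-alkoxy ketone (the bridging oxygen and carbonyl can chelate the metal) cleaves the C–O bond at the α-carbon, so the oxygen stays on the γ-carbon as the secondary alcohol with the configuration set in step 5.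

Step 7
Reactants: 11 (R)-1-phenylethyl 7-acetyl-6-hydroxy-1,4-dimethyl-3-oxocyclohept-4-ene-1-carboxylate
Product: 12 (R)-1-phenylethyl 7-acetyl-6-[(tert-butyldimethylsilyl)oxy]-1,4-dimethyl-3-oxocyclohept-4-ene-1-carboxylate
Conditions: TBSOTf, 2,6-lutidine, CH2Cl2, −78 °C
Reagents that add atoms: tert-butyldimethylsilyl trifluoromethanesulfonate CC(C)(C)[Si](C)(C)OS(=O)(=O)C(F)(F)F
Why: Silyl ether formation protects the β-hydroxy ketone against retro-aldol cleavage and keeps this alcohol out of the later oxidation.

Step 8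
Reactants: 12 (R)-1-phenylethyl 7-acetyl-6-[(tert-butyldimethylsilyl)oxy]-1,4-dimethyl-3-oxocyclohept-4-ene-1-carboxylate
Product: 13 4-[(tert-butyldimethylsilyl)oxy]-5-(1-hydroxyethyl)-6-(hydroxymethyl)-2,6-dimethylcyclohept-2-en-1-ol
Conditions: iBu2AlH (excess), CH2Cl2, −78 → 0 °C; Rochelle salt work-up
Reagents that add atoms: none
Why: Hydride reduction of ester (releasing the auxiliary), methyl ketone and enone (1,2) in one operation; the two new carbinol centres are expected as epimer mixtures and are removed again in step 9.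

Step 9
Reactants: 13 4-[(tert-butyldimethylsilyl)oxy]-5-(1-hydroxyethyl)-6-(hydroxymethyl)-2,6-dimethylcyclohept-2-en-1-ol
Product: 14 7-acetyl-6-[(tert-butyldimethylsilyl)oxy]-1,4-dimethyl-3-oxocyclohept-4-ene-1-carbaldehyde
Conditions: Dess–Martin periodinane (4 equiv), NaHCO3, CH2Cl2, 0 °C → rt
Reagents that add atoms: none
Why: Dess–Martin oxidation of all three hydroxyls gives the neopentyl aldehyde, the methyl ketone and the enone, i.e. the ester has been taken down to the aldehyde level without touching the ring stereocentres.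

Step 10
Reactants: 14 7-acetyl-6-[(tert-butyldimethylsilyl)oxy]-1,4-dimethyl-3-oxocyclohept-4-ene-1-carbaldehyde
Product: 15 trans-fused 4-[(tert-butyldimethylsilyl)oxy]-6,8a-dimethyl-3a,4,8,8a-tetrahydroazulene-3,7-dione
Conditions: dibenzylammonium trifluoroacetate, benzene, 50 °C
Reagents that add atoms: none
Why: The secondary ammonium salt should condense with the acetyl group to give the less substituted CH2= enamine, whose terminal carbon adds to the neighbouring aldehyde on the quaternary carbon; loss of water then gives the conjugated cyclopentenone. This is the intramolecular aldol condensation of a 1,4-keto aldehyde, the standard cyclopentenone annulation. The ring closes in the 5-(enolendo)-exo-trig mode onto an aldehyde that cannot enolise, and because acetyl and formyl are trans on the cycloheptene (fixed in step 5) the new ring is trans-fused. No stereocentre is created; the step must leave the ring-fusion CH (α to the ketone) unepimerised and the β-silyloxy group in place, which the nearly neutral amine-salt conditions and the slower enolisation toward the hindered methine should secure. The cycloheptenone carbonyl is far less electrophilic than the aldehyde and is not expected to compete.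

Step 11
Reactants: 15 trans-fused 4-[(tert-butyldimethylsilyl)oxy]-6,8a-dimethyl-3a,4,8,8a-tetrahydroazulene-3,7-dione
Product: 16 4-[(tert-butyldimethylsilyl)oxy]-3-hydroxy-3-isopropyl-6,8a-dimethyl-3a,4,8,8a-tetrahydroazulen-7(3H)-one
Conditions: iPrMgCl (1.1 equiv), LaCl3·2LiCl, THF, −78 °C
Reagents that add atoms: isopropylmagnesium chloride CC(C)[Mg]Cl
Why: Lanthanum-salt-promoted 1,2-addition of the Grignard reagent to the cyclopentenone, the less hindered and more electrophilic ketone (the cycloheptenone carbonyl is flanked by a neopentyl CH2 and the methyl-substituted alkene); attack anti to the angular methyl should place the new hydroxyl cis to it.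

Step 12
Reactants: 16 4-[(tert-butyldimethylsilyl)oxy]-3-hydroxy-3-isopropyl-6,8a-dimethyl-3a,4,8,8a-tetrahydroazulen-7(3H)-one
Product: 17 (3R,3aS,4S,8aR)-4-[(tert-butyldimethylsilyl)oxy]-3-hydroxy-3-isopropyl-6,8a-dimethyl-2,3,3a,4,8,8a-hexahydroazulen-7(1H)-one
Conditions: H2 (1 atm), RhCl(PPh3)3 (10 mol %), benzene, rt
Reagents that add atoms: none
Why: Homogeneous hydrogenation should reduce the cis-disubstituted cyclopentene and leave the trisubstituted, conjugated cycloheptenone alkene.

Step 13
Reactants: 17 (3R,3aS,4S,8aR)-4-[(tert-butyldimethylsilyl)oxy]-3-hydroxy-3-isopropyl-6,8a-dimethyl-2,3,3a,4,8,8a-hexahydroazulen-7(1H)-one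
Product: 18 (3R,3aS,4S,8aR)-3,4-dihydroxy-3-isopropyl-6,8a-dimethyl-2,3,3a,4,8,8a-hexahydroazulen-7(1H)-one
Conditions: HF·pyridine, THF, 0 °C → rt
Reagents that add atoms: none
Why: Fluoride-mediated silyl ether cleavage under buffered, non-basic conditions that should not isomerise the γ-hydroxy enone.

Step 14
Reactants: 18 (3R,3aS,4S,8aR)-3,4-dihydroxy-3-isopropyl-6,8a-dimethyl-2,3,3a,4,8,8a-hexahydroazulen-7(1H)-one; 19 (E)-3-(4-acetoxyphenyl)prop-2-enoic acid
Product: 21 (3R,3aS,4S,8aR)-3-hydroxy-3-isopropyl-6,8a-dimethyl-7-oxo-1,2,3,3a,4,7,8,8a-octahydroazulen-4-yl (E)-3-(4-acetoxyphenyl)prop-2-enoate, via (E)-3-(4-acetoxyphenyl)acryloyl chloride 20 (not isolated)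
Conditions: 19, (COCl)2, DMF (cat.), CH2Cl2, 0 °C → rt; then 18, pyridine, CH2Cl2, 0 °C → rt
Reagents that add atoms: none
Why: Acid chloride esterification; only the secondary alcohol should react, the tertiary carbinol being too hindered.

Step 15
Reactants: 21 (3R,3aS,4S,8aR)-3-hydroxy-3-isopropyl-6,8a-dimethyl-7-oxo-1,2,3,3a,4,7,8,8a-octahydroazulen-4-yl (E)-3-(4-acetoxyphenyl)prop-2-enoate
Product: 22 (3R,3aS,4S,8aR)-3-hydroxy-3-isopropyl-6,8a-dimethyl-7-oxo-1,2,3,3a,4,7,8,8a-octahydroazulen-4-yl (E)-3-(4-hydroxyphenyl)prop-2-enoate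
Conditions: pyrrolidine (3 equiv), CH2Cl2, 0 °C
Reagents that add atoms: none
Why: Aminolysis of the aryl acetate, which should be much faster than attack on the hindered alkyl cinnamate, frees the phenol.

**Compound list**

1 | 2-(diethoxyphosphoryl)propanoic acid | CCOP(=O)(OCC)C(C)C(=O)O | starting material
2 | (R)-1-phenylethanol | C[C@@H](O)c1ccccc1 | starting material
3 | (R)-1-phenylethyl 2-(diethoxyphosphoryl)propanoate (both epimers at the phosphonate carbon) | CCOP(=O)(OCC)C(C)C(=O)O[C@H](C)c1ccccc1 | intermediate
4 | methylglyoxal (2-oxopropanal) | CC(=O)C=O | starting material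
5 | (R)-1-phenylethyl (E)-2-methyl-4-oxopent-2-enoate | CC(=O)/C=C(\C)C(=O)O[C@H](C)c1ccccc1 | intermediate
6 | (3-methylfuran-2-yl)methanol | Cc1ccoc1CO | starting material
7 | 6-hydroxy-4-methyl-2H-pyran-3(6H)-one (racemic hemiacetal) | CC1=CC(O)OCC1=O | intermediate
8 | 4-methyl-5-oxo-5,6-dihydro-2H-pyran-2-yl acetate (racemic) | CC1=CC(OC(C)=O)OCC1=O | intermediate
9 | 4-methylpyrylium-3-olate (oxidopyrylium ylide, not isolated) | Cc1cc[o+]cc1[O-] | intermediate
10 | (R)-1-phenylethyl 6-endo-acetyl-3,7-dimethyl-2-oxo-8-oxabicyclo[3.2.1]oct-3-ene-7-exo-carboxylate (7-methyl endo; single diastereomer, configuration as in the SMILES) | CC1=C[C@H](O2)[C@@H](C(C)=O)[C@](C)(C(=O)O[C@H](C)c3ccccc3)[C@H]2C1=O | intermediate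
11 | (R)-1-phenylethyl 7-acetyl-6-hydroxy-1,4-dimethyl-3-oxocyclohept-4-ene-1-carboxylate (6-OH trans to 7-acetyl; acetyl trans to the carboxylate, cis to the 1-methyl) | CC1=C[C@H](O)[C@@H](C(C)=O)[C@](C)(C(=O)O[C@H](C)c2ccccc2)CC1=O | intermediate
12 | 6-O-tert-butyldimethylsilyl ether of 11 | CC1=C[C@H](O[Si](C)(C)C(C)(C)C)[C@@H](C(C)=O)[C@](C)(C(=O)O[C@H](C)c2ccccc2)CC1=O | intermediate
13 | 4-[(tert-butyldimethylsilyl)oxy]-5-(1-hydroxyethyl)-6-(hydroxymethyl)-2,6-dimethylcyclohept-2-en-1-ol (epimers at C1 and at the hydroxyethyl carbon; ring centres as in 12) | CC1=C[C@H](O[Si](C)(C)C(C)(C)C)[C@@H](C(C)O)[C@](C)(CO)CC1O | intermediate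
14 | 7-acetyl-6-[(tert-butyldimethylsilyl)oxy]-1,4-dimethyl-3-oxocyclohept-4-ene-1-carbaldehyde (ring centres as in 12) | CC1=C[C@H](O[Si](C)(C)C(C)(C)C)[C@@H](C(C)=O)[C@](C)(C=O)CC1=O | intermediate
15 | 4-[(tert-butyldimethylsilyl)oxy]-6,8a-dimethyl-3a,4,8,8a-tetrahydroazulene-3,7-dione (H-3a trans to the 8a-methyl; 4-silyloxy cis to H-3a) | CC1=C[C@H](O[Si](C)(C)C(C)(C)C)[C@@H]2[C@](C)(C=CC2=O)CC1=O | intermediate
16 | 4-[(tert-butyldimethylsilyl)oxy]-3-hydroxy-3-isopropyl-6,8a-dimethyl-3a,4,8,8a-tetrahydroazulen-7(3H)-one (3-OH cis to the 8a-methyl; other centres as in 15) | CC1=C[C@H](O[Si](C)(C)C(C)(C)C)[C@@H]2[C@](C)(C=C[C@@]2(O)C(C)C)CC1=O | intermediate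
17 | (3R,3aS,4S,8aR)-4-[(tert-butyldimethylsilyl)oxy]-3-hydroxy-3-isopropyl-6,8a-dimethyl-2,3,3a,4,8,8a-hexahydroazulen-7(1H)-one | CC1=C[C@H](O[Si](C)(C)C(C)(C)C)[C@@H]2[C@](C)(CC[C@@]2(O)C(C)C)CC1=O | intermediate
18 | (3R,3aS,4S,8aR)-3,4-dihydroxy-3-isopropyl-6,8a-dimethyl-2,3,3a,4,8,8a-hexahydroazulen-7(1H)-one | CC1=C[C@H](O)[C@@H]2[C@](C)(CC[C@@]2(O)C(C)C)CC1=O | intermediate
19 | (E)-3-(4-acetoxyphenyl)prop-2-enoic acid | CC(=O)Oc1ccc(/C=C/C(=O)O)cc1 | starting material
20 | (E)-3-(4-acetoxyphenyl)acryloyl chloride (not isolated) | CC(=O)Oc1ccc(/C=C/C(Cl)=O)cc1 | intermediate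
21 | (3R,3aS,4S,8aR)-3-hydroxy-3-isopropyl-6,8a-dimethyl-7-oxo-1,2,3,3a,4,7,8,8a-octahydroazulen-4-yl (E)-3-(4-acetoxyphenyl)prop-2-enoate | CC1=C[C@H](OC(=O)/C=C/c2ccc(OC(C)=O)cc2)[C@@H]2[C@](C)(CC[C@@]2(O)C(C)C)CC1=O | intermediate
22 | (3R,3aS,4S,8aR)-3-hydroxy-3-isopropyl-6,8a-dimethyl-7-oxo-1,2,3,3a,4,7,8,8a-octahydroazulen-4-yl (E)-3-(4-hydroxyphenyl)prop-2-enoate | CC1=C[C@H](OC(=O)/C=C/c2ccc(O)cc2)[C@@H]2[C@](C)(CC[C@@]2(O)C(C)C)CC1=O | target

**Step count**

Total: 15 steps. Longest linear sequence: 13 steps (steps 1, 2 and 5–15, or equally 3, 4 and 5–15).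

**Steps most likely to fail**

1. Step 5. The trisubstituted alkene may react too slowly with the ylide (which then dimerises). The ylide may also bond with the reverse orientation, or the ester may end endo, which would put the wrong configuration on the quaternary carbon. The auxiliary is not expected to bias the face, so it only allows separation. Fallback: starting from 8, the cis-configured alkene (R)-1-phenylethyl (Z)-2-methyl-4-oxopent-2-enoate F1 (from 5 by sensitised photoisomerisation) would be used. With both carbonyl groups on one side, the all-exo transition state should dominate and give the 6-exo-acetyl cycloadduct F2, in which the quaternary carbon already has the required ester-exo arrangement. DBU would then epimerise the acetyl-bearing carbon to the more stable trans arrangement, which is 10.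

2. Step 11. The organometallic may also add to the cycloheptenone carbonyl, or approach the cyclopentenone from the face of the angular methyl. Fallback: starting from 15, the cycloheptenone would first be masked in the flask as its lithium dienolate F3 (LiN(SiMe3)2, THF, −78 °C, kinetic deprotonation at the CH2 next to the quaternary carbon). The isopropyl reagent would then be added to the only remaining ketone, and aqueous work-up would return the enone, giving 16.

3. Step 10. Enolisation toward the ring-fusion CH could epimerise it (leading to the cis-fused enone) or expel the β-silyloxy group before the ring closes. Fallback: starting from 14, the regiodefined bis(trimethylsilyl enol ether) F4 would be made under kinetic conditions (Me3SiOTf, Et3N, CH2Cl2, −78 °C). An intramolecular Mukaiyama aldol addition (BF3·OEt2, −78 °C) would give the β-hydroxy cyclopentanone F5, and mild acid-catalysed dehydration (TsOH, benzene) would then give 15.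

**Further compounds**

F1 | step 5 | (R)-1-phenylethyl (Z)-2-methyl-4-oxopent-2-enoate | CC(=O)/C=C(/C)C(=O)O[C@H](C)c1ccccc1
F2 | step 5 | (R)-1-phenylethyl 6-exo-acetyl-3,7-dimethyl-2-oxo-8-oxabicyclo[3.2.1]oct-3-ene-7-exo-carboxylate (acetyl epimer of 10) | CC1=C[C@H](O2)[C@H](C(C)=O)[C@](C)(C(=O)O[C@H](C)c3ccccc3)[C@H]2C1=O
F3 | step 11 | lithium dienolate of 15 (enolised toward the CH2 next to the quaternary carbon) | [Li+].CC1=C[C@H](O[Si](C)(C)C(C)(C)C)[C@@H]2[C@](C)(C=CC2=O)C=C1[O-]
F4 | step 10 | bis(trimethylsilyl enol ether) of 14 (at the acetyl CH3 and at the cycloheptenone CH2) | CC1=C[C@H](O[Si](C)(C)C(C)(C)C)[C@@H](C(=C)O[Si](C)(C)C)[C@](C)(C=O)C=C1O[Si](C)(C)C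
F5 | step 10 | 4-[(tert-butyldimethylsilyl)oxy]-1-hydroxy-6,8a-dimethyl-1,2,3a,4,8,8a-hexahydroazulene-3,7-dione (aldol, epimers at the carbinol carbon) | CC1=C[C@H](O[Si](C)(C)C(C)(C)C)[C@@H]2[C@](C)(C(O)CC2=O)CC1=O
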